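3 questions stand on this flask, and I want to meet them with one concentration read from the runs.

the same everywhere: catalyst 0.0500 M

| flask | substrate | coupling partner | time |
|---|---|---|---|
| elm | 0.500 M | 1.25 M |  |
| alder | 0.250 M | 1.00 M |  |
| oak | 0.500 M | 1.90 M |  |
| ash | 0.500 M | 3.70 M | 6.9 min |

| run | time / min | [target] / M |
|---|---|---|
| elm run | 1.1 | 0.0534 |
| elm run | 2.3 | 0.0959 |
| elm run | 3.5 | 0.1359 |
| elm run | 4.6 | 0.1556 |
| elm run | 5.8 | 0.1771 |
| elm run | 6.9 | 0.1836 |
| alder run | 1.1 | 0.0261 |
| alder run | 2.3 | 0.0592 |
| alder run | 3.5 | 0.0820 |
| alder run | 4.6 | 0.0958 |
| alder run | 5.8 | 0.1003 |
| alder run | 6.9 | 0.1064 |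
| oak run | 1.1 | 0.0688 |
| oak run | 2.3 | 0.1329 |
| oak run | 3.5 | 0.1756 |
| oak run | 4.6 | 0.2043 |
| oak run | 5.8 | 0.2212 |
| oak run | 6.9 | 0.2360 |

(scatter of a reading: 0.002 M)

- reaction order in [coupling partner] at the outset, round the charge of the elm run, defined at two percent of the substrate turned into target
- reaction order in [substrate] at the outset, round the charge of the elm run, defined at two percent of the substrate turned into target (one fixed amount of target, the same in the runs compared)
- target in the ash run at 6.9 min, as a share of the substrate charged

- Overall: substrate + coupling partner -> target, with catalyst as catalyst.
- Constant volume, constant temperature.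
- What is held in complexes is read along with the free species.
- An order is taken over about fifteen percent of the charge, up and down.

I turn the coupling partner first. By hand, a first-order partner would lift the rate by the charge ratio from elm to oak, 1.52. I take the first readings, at 1.1 min, as the measure of the early rate: the oak run has made 0.0688 M and the elm run 0.0534 M, a ratio of 1.29, less than the charge ratio. So I assume the rate bends towards a ceiling as ceiling × R/(h + R), with R the partner concentration and the substrate held at 0.500 M. The two readings give 2.37 M, a loose reading. This h is the partner concentration at which the rate stands at half its ceiling, an apparent Michaelis constant. On that curve the order in partner is h/(h + R), which at the elm charge is 0.654.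

Next I turn the substrate. The alder run has half the substrate of the elm run and also less partner, and by hand a first-order substrate would leave a ratio of 0.500 once the partner's part is removed. The curve puts that part at 0.859. To lessen the scatter I add the first two readings of each run, which gives alder over elm 0.571. Dividing by the partner's part leaves the substrate's part at 0.665, more than the first-order ratio, and that makes my order in substrate 0.589.

Last I turn the partner up to 3.70 M in the ash run, which lies above h. The curve lifts the rate over elm by 1.76, not the 2.96 of the charges. Oak's target at 6.9 min stands 1.29 times elm's 0.1836 M, close to the ratio of their first readings, so I scale elm's reading by the factor from the curve and reckon 64.8 % of the substrate for the ash run.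

The forecast gives an order of 0.65 in partner, an order of 0.7 in substrate and 63 % for the ash run, and of the step from elm to oak it says “the partner is partly saturating”. My substrate order is lower than its value, and my ash share is higher.

The flask gives an order of 0.67 in partner, an order of 0.47 in substrate and 57.2 % for the ash run, from these steps:

catalyst + substrate ⇌ catalyst-substrate complex (9.180 M⁻¹ min⁻¹, 0.9240 min⁻¹); catalyst-substrate complex + coupling partner → target + catalyst (1.638 M⁻¹ min⁻¹); coupling partner → lost reagent (0.08280 min⁻¹); target → decomposed product (0.09060 min⁻¹) The power-law fit puts the ash run at 70.4 %, above the flask. The ash target at 6.9 min is 0.286 M, which is 1.56 times the elm reading, less than the factor from h. Held at the ash charge, h gives an order in partner of 0.390, below the 0.654 at the elm charge.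

Readings and results are simulated with made-up constants; noise was put on by code.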